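55.0 turnovers is what the flask's reagent charge buys from its catalyst, counting one reagent spent and one product made per turnover. The reagent is the limiting reagent, 0.0550 M against 0.100 M of both substrates together. If that product ends racemic, left-handed product stands at 27.5% of the substrates charged. I call this the racemic level: half of the product the turnovers can make.

| setting | Sunday's | Saturday's | Tuesday's | flask |
|---|---|---|---|---|
| left-handed substrate | 0.050 M | 0.050 M | 0.050 M | 0.050 M |
| right-handed substrate | 0.050 M | 0.050 M | 0.050 M | 0.050 M |
| reagent | 0.055 M | 0.055 M | 0.083 M | 0.0550 M |
| catalyst | 0.67 mM | 1.5 mM | 1 mM | 1.0 mM |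
| remark | run made earlier | run made earlier | run made earlier |  |
| time |  |  |  | 20 h |

- Sunday's (time / h: left-handed product / %): 0.667: 22.1; 1.33: 28.3; 2.50: 31.1; 4.00: 30.9; 8.00: 29.1; 15.0: 28.2
- Saturday's (time / h: left-handed product / %): 0.667: 29.6; 1.33: 32.0; 2.50: 32.4; 4.00: 31.7; 8.00: 28.7; 15.0: 28.0
- Tuesday's (time / h: left-handed product / %): 0.667: 33.8; 1.33: 39.4; 3.00: 41.9; 8.00: 41.8; 15.0: 42.4

(scatter of a reading: 0.5 percentage points)

- catalyst is single-handed; left-handed substrate and right-handed substrate are mirror images of each other, charged as a racemate, each of them at the stated concentration

* time up to 20 h at which left-handed product stands highest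
* the amount of left-handed product, in percent of the left-handed substrate and right-handed substrate together charged, at that time

I run the flask in slow motion from the earlier runs. In the first instants left-handed product climbs faster with more catalyst: after 0.667 h, Saturday's run, with 1.5 mM, reads 29.6%, while Sunday's, with 0.67 mM, reads 22.1%.

In the middle the climb stops. Sunday's and Saturday's runs both read highest at 2.50 h, Sunday's at 31.1% and Saturday's at 32.4%, and both readings stand above the racemic level. So in these two runs left-handed product is ahead of right-handed product, and that lead is what is about to shrink.

At the end, after 15.0 h, they read 28.2% and 28.0%, close to the level. Tuesday's run, with 0.083 M of reagent, has a level of 41.5% and reads 42.4%.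

With 1.0 mM of catalyst, between the charges of Sunday's and Saturday's runs, I expect the flask to peak near 2.50 h, between the heights those two runs read. The forecast gives 2.5 h (1.7 h to 3.5 h) and 31.9% (31.1% to 32.7%), holding that “more catalyst gives a slightly earlier and higher peak”.

The flask peaks at 2.48 h with 31.5% of left-handed product, while right-handed product stands at 22.0%.

    reagent + catalyst + left-handed substrate → catalyst + left-handed product (k = 39000 /M²/h)
    left-handed product ⇌ right-handed product (k = 0.100 /h)
    reagent + catalyst + right-handed substrate → catalyst + right-handed product (k = 17000 /M²/h)

After 20.0 h the flask holds 27.6% of left-handed product and 27.4% of right-handed product, against a racemic level of 27.5%. The neighbour charged with 0.022 M of reagent buys 22.0 turnovers, so its racemic level is 11.0%, and after 20.0 h it holds 11.1% of left-handed product.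

The readings stem from a simulated flask on assumed constants, noise included.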